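Ring B, the 2-bromoresorcinol ring, is built rather than bought. Its carbons C1 to C3 carry O, Br, O and C5 carries the chain, which is the pattern a vinylketene and a C-silylated siloxyalkyne deliver. In one operation an α-diazo enone is converted by light and then heat into the benzene ring, with four new C–C bonds, hydroxyl at C1, silyloxy at C3 and SiMe3 at C2 as placeholder for bromine. The precursor is a (5Z)-1-diazo-3-methylidenehept-5-en-2-one whose C7 bears ring A (4-bromo-5-methoxy-2-silyloxyphenyl); the Z-alkene comes from cis-1,4-dichloro-2-butene. Ipso-bromodesilylation and one fluoride treatment finish colpol.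

Key step: step 7

Remark: the C-silyl ynolate is generated from (trimethylsilyl)diazomethane and CO, because ester homologation of ethyl (trimethylsilyl)acetate would put CH2SiMe3, one carbon too many, on the alkyne.
Remark: the ring A hydroxyl is carried as a triisopropylsilyl ether so that a single fluoride treatment frees all hydroxyls at the end.

Step 1
Reactants: 1 3-bromo-4-methoxyphenol; 2 cis-1,4-dichloro-2-butene
Product: 3 5-bromo-2-[(2Z)-4-chlorobut-2-en-1-yl]-4-methoxyphenol
Conditions: NaH (0.95 equiv), toluene, rt; then 2 (5 equiv), 80 °C (suspension); aq. NH4Cl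
Reagents that add atoms: none
Why: Heterogeneous ortho-C-allylation of a sodium phenoxide in a non-polar solvent (Claisen-type phenoxide C-alkylation) should join the less hindered ortho carbon, para to bromine, to one primary allylic carbon of 2 by SN2 displacement, which keeps the Z-alkene, while the excess of 2 limits double arylation; no stereocentre is formed.

Step 2
Reactants: 3 5-bromo-2-[(2Z)-4-chlorobut-2-en-1-yl]-4-methoxyphenol
Product: 4 {5-bromo-2-[(2Z)-4-chlorobut-2-en-1-yl]-4-methoxyphenoxy}tri(propan-2-yl)silane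
Conditions: TIPSOTf, 2,6-lutidine, CH2Cl2, 0 °C
Reagents that add atoms: triisopropylsilyl trifluoromethanesulfonate, CC(C)[Si](OS(=O)(=O)C(F)(F)F)(C(C)C)C(C)C
Why: O-silylation of the phenol with a silyl triflate and a hindered pyridine base should be fast and leave the allylic chloride untouched, and the bulky aryl silyl ether is chosen because it tolerates carbonate, amide base, light and heat and is removed together with the ring B silyl ether in the last step.

Step 3
Reactants: 4 {5-bromo-2-[(2Z)-4-chlorobut-2-en-1-yl]-4-methoxyphenoxy}tri(propan-2-yl)silane; 5 dimethyl (2-oxopropyl)phosphonate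
Product: 6 dimethyl {(5Z)-7-[4-bromo-5-methoxy-2-(triisopropylsilyloxy)phenyl]-2-oxohept-5-en-3-yl}phosphonate (racemic at C3)
Conditions: 5 (1.5 equiv), NaH, THF, 0 °C; then 4, THF–DMF, rt to 45 °C
Reagents that add atoms: none
Why: Alkylation of the sodium enolate of a β-ketophosphonate at its doubly activated carbon by SN2 displacement of the primary allylic chloride should attach the chain with the Z-alkene intact; the stereocentre at C3 arises racemic and is erased in step 4.

Step 4
Reactants: 6 dimethyl {(5Z)-7-[4-bromo-5-methoxy-2-(triisopropylsilyloxy)phenyl]-2-oxohept-5-en-3-yl}phosphonate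
Product: 7 (5Z)-7-[4-bromo-5-methoxy-2-(triisopropylsilyloxy)phenyl]-3-methylidenehept-5-en-2-one
Conditions: 37% aq. HCHO, K2CO3, THF–H2O, rt
Reagents that add atoms: formaldehyde, C=O
Why: Horner–Wadsworth–Emmons methylenation of the α-substituted β-ketophosphonate with aqueous formaldehyde and carbonate should give the α-methylidene ketone under conditions too mild to touch the aryl silyl ether, the aryl bromide or the skipped alkene.

Step 5
Reactants: 7 (5Z)-7-[4-bromo-5-methoxy-2-(triisopropylsilyloxy)phenyl]-3-methylidenehept-5-en-2-one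
Product: 9 (5Z)-7-[4-bromo-5-methoxy-2-(triisopropylsilyloxy)phenyl]-1-diazo-3-methylidenehept-5-en-2-one, via trifluoroacetyl diketone 8 (not isolated)
Conditions: LiN(SiMe3)2, THF, −78 °C; CF3CO2CH2CF3, −78 °C; then MsN3, Et3N, H2O (1 equiv), MeCN, rt
Reagents that add atoms: methanesulfonyl azide, CS(=O)(=O)N=[N+]=[N-]; 2,2,2-trifluoroethyl trifluoroacetate, O=C(OCC(F)(F)F)C(F)(F)F (its trifluoroacetyl group stays in 8 only)
Why: Detrifluoroacetylative diazo transfer: the kinetic lithium enolate of the methyl ketone is C-acylated by the trifluoroacetate ester, and the activated diketone 8 takes the diazo group from the sulfonyl azide while the trifluoroacetyl group leaves as the N-acylsulfonamide, a sequence that works on enones where direct diazo transfer fails.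

Step 6
Reactants: 10 (trimethylsilyl)diazomethane
Product: 12 trimethyl{[tri(propan-2-yl)silyl]oxyethynyl}silane, via lithium silylynolate 11 (not isolated)
Conditions: n-BuLi, THF, −78 °C; CO (1 atm), −78 to 0 °C; TIPSCl, −78 °C to rt
Reagents that add atoms: carbon monoxide, [C-]#[O+]; chlorotriisopropylsilane, CC(C)[Si](Cl)(C(C)C)C(C)C; n-butyllithium, [Li]CCCC (its lithium stays in 11 only)
Why: Lithiated (trimethylsilyl)diazomethane should add CO and lose N2 to give the silylynolate 11 (ynolate formation from a lithiated diazo compound and carbon monoxide), and the bulky chlorosilane should silylate this ambident anion at oxygen (ynolate O-silylation to a silyl ynol ether), whereas small chlorosilanes would react at carbon.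

Step 7
Reactants: 9 (5Z)-7-[4-bromo-5-methoxy-2-(triisopropylsilyloxy)phenyl]-1-diazo-3-methylidenehept-5-en-2-one; 12 trimethyl{[tri(propan-2-yl)silyl]oxyethynyl}silane
Product: 17 5-{(2Z)-4-[4-bromo-5-methoxy-2-(triisopropylsilyloxy)phenyl]but-2-en-1-yl}-3-(triisopropylsilyloxy)-2-(trimethylsilyl)phenol, via vinylketene 13 (not isolated), via vinylcyclobutenone 14 (not isolated), via dienylketene 15 (not isolated), via cyclohexadienone 16 (not isolated)
Conditions: 12 (2 equiv), hν (365 nm), degassed CH2Cl2, rt; then toluene, 90 °C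
Reagents that add atoms: none
Why: Irradiation of the s-cis diazo enone 9 triggers a Wolff rearrangement in which the alkenyl carbon C3 migrates to the diazo carbon as N2 leaves, giving vinylketene 13; its ketene C=C adds to siloxyalkyne 12 in a polar [2+2] cycloaddition to cyclobutenone 14, and heating opens 14 reversibly by 4π conrotation to dienylketene 15, which closes between the ketene carbon and the methylidene carbon and tautomerises from dienone 16 to phenol 17. The closest known reaction type is the photochemical Danheiser benzannulation of α-diazo enones with siloxyalkynes. The one ring formed, benzene ring B, is closed by a thermal disrotatory 6π electrocyclisation of 15, after which enolisation makes it aromatic. No stereocentre remains, since C4 of 14 is formed racemic and is lost on ring opening, and the Z-alkene of the chain is a spectator. The step needs the order hydroxyl, SiMe3, silyloxy at C1, C2, C3, which is secured by the polarisation of 12: its oxygen makes the silicon-bearing carbon nucleophilic, so this carbon bonds to the ketene carbonyl carbon while oxygen and the β-silicon stabilise the developing charge. It also needs Wolff rearrangement to win over carbene addition to the C5=C6 alkene and over C–Br photolysis, which is secured by direct excitation of the diazo chromophore at long wavelength without metal or sensitiser, and the excess of 12 should outrun ketene dimerisation and acylation of 17.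

Step 8
Reactants: 17 5-{(2Z)-4-[4-bromo-5-methoxy-2-(triisopropylsilyloxy)phenyl]but-2-en-1-yl}-3-(triisopropylsilyloxy)-2-(trimethylsilyl)phenol
Product: 18 2-bromo-5-{(2Z)-4-[4-bromo-5-methoxy-2-(triisopropylsilyloxy)phenyl]but-2-en-1-yl}-3-(triisopropylsilyloxy)phenol
Conditions: NBS (1.0 equiv), MeCN, −20 to 0 °C, dark; aq. Na2S2O3
Reagents that add atoms: N-bromosuccinimide, O=C1CCC(=O)N1Br
Why: Electrophilic ipso-bromodesilylation: bromine from NBS attacks the silicon-bearing C2, which is activated by both flanking oxygens and gives a β-silyl-stabilised arenium ion that loses the silyl group, a path expected to be faster than substitution at the C4 and C6 hydrogens, at ring A or at the alkene at low temperature with one equivalent of reagent.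

Step 9
Reactants: 18 2-bromo-5-{(2Z)-4-[4-bromo-5-methoxy-2-(triisopropylsilyloxy)phenyl]but-2-en-1-yl}-3-(triisopropylsilyloxy)phenol
Product: 19 colpol, 2-bromo-5-[(2Z)-4-(4-bromo-2-hydroxy-5-methoxyphenyl)but-2-en-1-yl]benzene-1,3-diol
Conditions: TBAF, AcOH, THF, 0 °C to rt
Reagents that add atoms: none
Why: Fluoride-induced cleavage of both aryl silyl ethers (Si–F bond formation) should free the remaining hydroxyls in one operation, and buffering with acetic acid keeps the medium nearly neutral so that the doubly benzylic Z-alkene does not migrate.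

Compound list
1 | 3-bromo-4-methoxyphenol | COc1ccc(O)cc1Br | starting material
2 | cis-1,4-dichloro-2-butene | ClC/C=C\CCl | starting material
3 | 5-bromo-2-[(2Z)-4-chlorobut-2-en-1-yl]-4-methoxyphenol | COc1cc(C/C=C\CCl)c(O)cc1Br | intermediate
4 | {5-bromo-2-[(2Z)-4-chlorobut-2-en-1-yl]-4-methoxyphenoxy}tri(propan-2-yl)silane | COc1cc(C/C=C\CCl)c(O[Si](C(C)C)(C(C)C)C(C)C)cc1Br | intermediate
5 | dimethyl (2-oxopropyl)phosphonate | CC(=O)CP(=O)(OC)OC | starting material
6 | dimethyl {(5Z)-7-[4-bromo-5-methoxy-2-(triisopropylsilyloxy)phenyl]-2-oxohept-5-en-3-yl}phosphonate, racemic at C3 | CC(=O)C(C/C=C\Cc1cc(OC)c(Br)cc1O[Si](C(C)C)(C(C)C)C(C)C)P(=O)(OC)OC | intermediate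
7 | (5Z)-7-[4-bromo-5-methoxy-2-(triisopropylsilyloxy)phenyl]-3-methylidenehept-5-en-2-one | CC(=O)C(=C)C/C=C\Cc1cc(OC)c(Br)cc1O[Si](C(C)C)(C(C)C)C(C)C | intermediate
8 | (7Z)-9-[4-bromo-5-methoxy-2-(triisopropylsilyloxy)phenyl]-1,1,1-trifluoro-5-methylidenenon-7-ene-2,4-dione | O=C(CC(=O)C(=C)C/C=C\Cc1cc(OC)c(Br)cc1O[Si](C(C)C)(C(C)C)C(C)C)C(F)(F)F | intermediate (not isolated)
9 | (5Z)-7-[4-bromo-5-methoxy-2-(triisopropylsilyloxy)phenyl]-1-diazo-3-methylidenehept-5-en-2-one | C=C(C/C=C\Cc1cc(OC)c(Br)cc1O[Si](C(C)C)(C(C)C)C(C)C)C(=O)C=[N+]=[N-] | intermediate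
10 | (trimethylsilyl)diazomethane | C[Si](C)(C)C=[N+]=[N-] | starting material
11 | lithium 2-(trimethylsilyl)ethyn-1-olate | [Li+].[O-]C#C[Si](C)(C)C | intermediate (not isolated)
12 | trimethyl{[tri(propan-2-yl)silyl]oxyethynyl}silane | CC(C)[Si](OC#C[Si](C)(C)C)(C(C)C)C(C)C | intermediate
13 | (5Z)-7-[4-bromo-5-methoxy-2-(triisopropylsilyloxy)phenyl]-3-methylidenehepta-1,5-dien-1-one | O=C=CC(=C)C/C=C\Cc1cc(OC)c(Br)cc1O[Si](C(C)C)(C(C)C)C(C)C | intermediate (not isolated)
14 | 4-{(4Z)-6-[4-bromo-5-methoxy-2-(triisopropylsilyloxy)phenyl]hexa-1,4-dien-2-yl}-3-(triisopropylsilyloxy)-2-(trimethylsilyl)cyclobut-2-en-1-one, racemic at C4 | O=C1C([Si](C)(C)C)=C(O[Si](C(C)C)(C(C)C)C(C)C)C1C(=C)C/C=C\Cc2cc(OC)c(Br)cc2O[Si](C(C)C)(C(C)C)C(C)C | intermediate (not isolated)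
15 | (3E,7Z)-9-[4-bromo-5-methoxy-2-(triisopropylsilyloxy)phenyl]-5-methylidene-3-(triisopropylsilyloxy)-2-(trimethylsilyl)nona-1,3,7-trien-1-one | O=C=C([Si](C)(C)C)/C(O[Si](C(C)C)(C(C)C)C(C)C)=C\C(=C)C/C=C\Cc2cc(OC)c(Br)cc2O[Si](C(C)C)(C(C)C)C(C)C | intermediate (not isolated)
16 | 5-{(2Z)-4-[4-bromo-5-methoxy-2-(triisopropylsilyloxy)phenyl]but-2-en-1-yl}-3-(triisopropylsilyloxy)-2-(trimethylsilyl)cyclohexa-2,4-dien-1-one | O=C1CC(C/C=C\Cc2cc(OC)c(Br)cc2O[Si](C(C)C)(C(C)C)C(C)C)=CC(O[Si](C(C)C)(C(C)C)C(C)C)=C1[Si](C)(C)C | intermediate (not isolated)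
17 | 5-{(2Z)-4-[4-bromo-5-methoxy-2-(triisopropylsilyloxy)phenyl]but-2-en-1-yl}-3-(triisopropylsilyloxy)-2-(trimethylsilyl)phenol | Oc1cc(C/C=C\Cc2cc(OC)c(Br)cc2O[Si](C(C)C)(C(C)C)C(C)C)cc(O[Si](C(C)C)(C(C)C)C(C)C)c1[Si](C)(C)C | intermediate
18 | 2-bromo-5-{(2Z)-4-[4-bromo-5-methoxy-2-(triisopropylsilyloxy)phenyl]but-2-en-1-yl}-3-(triisopropylsilyloxy)phenol | Oc1cc(C/C=C\Cc2cc(OC)c(Br)cc2O[Si](C(C)C)(C(C)C)C(C)C)cc(O[Si](C(C)C)(C(C)C)C(C)C)c1Br | intermediate
19 | colpol, 2-bromo-5-[(2Z)-4-(4-bromo-2-hydroxy-5-methoxyphenyl)but-2-en-1-yl]benzene-1,3-diol | COc1cc(C/C=C\Cc2cc(O)c(Br)c(O)c2)c(O)cc1Br | target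

Total step count: 9. Longest linear sequence: 8 (steps 1 to 5 and 7 to 9); step 6 is a one-step side branch.

Steps most likely to fail

Step 7. Capture of the photogenerated vinylketene by the hindered, silicon-bearing alkyne carbon may be slower than ketene dimerisation or acylation of the newly formed phenol. Carbene-type addition to the chain alkene or photolytic loss of aryl bromine may also divert the diazo ketone. The fallback brings ring B in ready-made with its bromine and joins it at the C3–C4 bond of the chain by an alkenyl–benzyl Negishi coupling that retains geometry. It sets out from 4 and comes back to the route at 19.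
- Ozonolysis of 4 (O3, CH2Cl2, −78 °C; PPh3) should give [4-bromo-5-methoxy-2-(triisopropylsilyloxy)phenyl]acetaldehyde F1.
- Stork–Zhao olefination ((iodomethyl)triphenylphosphonium iodide, NaN(SiMe3)2, THF, −78 °C) should turn it into the Z-alkenyl iodide {5-bromo-2-[(2Z)-3-iodoprop-2-en-1-yl]-4-methoxyphenoxy}tri(propan-2-yl)silane F2.
- Commercial methyl 4-bromo-3,5-dihydroxybenzoate is silylated (TIPSCl, imidazole, DMF) to methyl 4-bromo-3,5-bis(triisopropylsilyloxy)benzoate F3.
- Reduction (i-Bu2AlH, CH2Cl2, −78 °C) gives [4-bromo-3,5-bis(triisopropylsilyloxy)phenyl]methanol F4, and Appel bromination (CBr4, PPh3) gives {[2-bromo-5-(bromomethyl)-1,3-phenylene]bis(oxy)}bis[tri(propan-2-yl)silane] F5.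
- Zinc insertion (Zn dust, LiCl, THF) gives [4-bromo-3,5-bis(triisopropylsilyloxy)benzyl]zinc bromide F6.
- F6 should couple with F2 under Pd(PPh3)4 (zerovalent palladium) at rt, the alkenyl iodide reacting far faster than either aryl bromide, to give the tris(triisopropylsilyl) ether of colpol F7.
- Fluoride as in step 9 then gives 19.

Step 1. The ambident phenoxide may be alkylated at oxygen. The product phenoxide may also close onto its own allylic chloride, by five-membered SN2' or seven-membered SN2 ether formation. A second phenoxide may displace the remaining chloride, and the crowded ortho carbon next to bromine may compete. The fallback makes the aryl–CH2 bond from an arylmagnesium reagent whose oxygen is already silylated, so that no phenoxide is present. It sets out from 1 and comes back at 4.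
- Iodination (NIS, TsOH cat., MeCN) at the free ortho carbon para to bromine should give 5-bromo-2-iodo-4-methoxyphenol F8.
- Silylation (TIPSOTf, 2,6-lutidine, CH2Cl2) gives (5-bromo-2-iodo-4-methoxyphenoxy)tri(propan-2-yl)silane F9.
- Iodine–magnesium exchange (i-PrMgCl·LiCl, THF, −20 °C), which leaves the aryl bromide alone, gives [4-bromo-5-methoxy-2-(triisopropylsilyloxy)phenyl]magnesium chloride F10.
- Rapid addition of F10 to an excess of 2 with Li2CuCl4 (cat.) in THF at −30 °C should give 4 by copper-catalysed Grignard substitution at the primary allylic carbon.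

Step 8. Bromination at the C–H positions C4 and C6 of ring B, para and ortho to the free hydroxyl, may compete with ipso attack at C2. Traces of HBr may also cause protodesilylation. The fallback sets the regiochemistry by selective reductive debromination and no longer depends on ipso selectivity. It sets out from 17 and comes back at 19.
- Excess NBS (3 equiv, MeCN, 0 °C) should brominate C2 (ipso), C4 and C6 to give 2,4,6-tribromo-3-{(2Z)-4-[4-bromo-5-methoxy-2-(triisopropylsilyloxy)phenyl]but-2-en-1-yl}-5-(triisopropylsilyloxy)phenol F11.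
- Fluoride (TBAF, AcOH, THF) gives 2,4,6-tribromo-5-[(2Z)-4-(4-bromo-2-hydroxy-5-methoxyphenyl)but-2-en-1-yl]benzene-1,3-diol F12.
- Na2SO3 and NaOH in aqueous MeOH at rt should remove the two bromines para to a hydroxyl (C4 and C6) through the keto tautomer, as in the preparation of 2-bromoresorcinol from 2,4,6-tribromoresorcinol. The bromine at C2 and the ring A bromine, which is meta to its hydroxyl, should stay, giving 19.

Further compounds
F1 | step 7 | [4-bromo-5-methoxy-2-(triisopropylsilyloxy)phenyl]acetaldehyde | COc1cc(CC=O)c(O[Si](C(C)C)(C(C)C)C(C)C)cc1Br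
F2 | step 7 | {5-bromo-2-[(2Z)-3-iodoprop-2-en-1-yl]-4-methoxyphenoxy}tri(propan-2-yl)silane | COc1cc(C/C=C\I)c(O[Si](C(C)C)(C(C)C)C(C)C)cc1Br
F3 | step 7 | methyl 4-bromo-3,5-bis(triisopropylsilyloxy)benzoate | COC(=O)c1cc(O[Si](C(C)C)(C(C)C)C(C)C)c(Br)c(O[Si](C(C)C)(C(C)C)C(C)C)c1
F4 | step 7 | [4-bromo-3,5-bis(triisopropylsilyloxy)phenyl]methanol | OCc1cc(O[Si](C(C)C)(C(C)C)C(C)C)c(Br)c(O[Si](C(C)C)(C(C)C)C(C)C)c1
F5 | step 7 | {[2-bromo-5-(bromomethyl)-1,3-phenylene]bis(oxy)}bis[tri(propan-2-yl)silane] | BrCc1cc(O[Si](C(C)C)(C(C)C)C(C)C)c(Br)c(O[Si](C(C)C)(C(C)C)C(C)C)c1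
F6 | step 7 | [4-bromo-3,5-bis(triisopropylsilyloxy)benzyl]zinc bromide | Br[Zn]Cc1cc(O[Si](C(C)C)(C(C)C)C(C)C)c(Br)c(O[Si](C(C)C)(C(C)C)C(C)C)c1
F7 | step 7 | tris(triisopropylsilyl) ether of colpol, {[2-bromo-5-{(2Z)-4-[4-bromo-5-methoxy-2-(triisopropylsilyloxy)phenyl]but-2-en-1-yl}-1,3-phenylene]bis(oxy)}bis[tri(propan-2-yl)silane] | COc1cc(C/C=C\Cc2cc(O[Si](C(C)C)(C(C)C)C(C)C)c(Br)c(O[Si](C(C)C)(C(C)C)C(C)C)c2)c(O[Si](C(C)C)(C(C)C)C(C)C)cc1Br
F8 | step 1 | 5-bromo-2-iodo-4-methoxyphenol | COc1cc(I)c(O)cc1Br
F9 | step 1 | (5-bromo-2-iodo-4-methoxyphenoxy)tri(propan-2-yl)silane | COc1cc(I)c(O[Si](C(C)C)(C(C)C)C(C)C)cc1Br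
F10 | step 1 | [4-bromo-5-methoxy-2-(triisopropylsilyloxy)phenyl]magnesium chloride | COc1cc([Mg]Cl)c(O[Si](C(C)C)(C(C)C)C(C)C)cc1Br
F11 | step 8 | 2,4,6-tribromo-3-{(2Z)-4-[4-bromo-5-methoxy-2-(triisopropylsilyloxy)phenyl]but-2-en-1-yl}-5-(triisopropylsilyloxy)phenol | Oc1c(Br)c(C/C=C\Cc2cc(OC)c(Br)cc2O[Si](C(C)C)(C(C)C)C(C)C)c(Br)c(O[Si](C(C)C)(C(C)C)C(C)C)c1Br
F12 | step 8 | 2,4,6-tribromo-5-[(2Z)-4-(4-bromo-2-hydroxy-5-methoxyphenyl)but-2-en-1-yl]benzene-1,3-diol | Oc1c(Br)c(C/C=C\Cc2cc(OC)c(Br)cc2O)c(Br)c(O)c1Br
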